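**Retrosynthetic overview**

1. Ring locants used below: C1 (acyloxy carbinol), C2=C3 (cis), C4 (quaternary), C5, C6=C7 (C7 carries the formyl carbon C12), C8, C9, C10–C11 (oxirane, methyl on C11). The senecioate is introduced last by Mitsunobu inversion at C1; before that the oxirane is fused onto C10=C11 by a matched, hydroxyl-directed Sharpless epoxidation.
2. Key disconnection C8–C9: the 11-membered carbocycle (the first ring formed; the oxirane is fused last) is closed by intramolecular SN2' attack of a C9 α-sulfonyl allyl anion on the C8 methylene of a Morita–Baylis–Hillman acetate, C8H2=C7(CO2Me)–C6H(OAc). The same step creates the C6=C7 olefin.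
3. Enabling feature: at the alkene oxidation level the ring atoms C6=C7–C8–C9–C10=C11 are a 1,5-diene, so C8–C9 is the link between two allyl units. C8 is the CH2 on the α-carbon C7 of the enal (a Baylis–Hillman retron) and C9 is allylic to C10=C11, the precursor of the oxirane. The cis C2=C3 olefin and the quaternary C4 fold the chain.
4. Open-chain precursor: C1–C2 by catalytic asymmetric alkynylation of (E)-4-acetoxy-2-methylbut-2-enal (C9, C10, C11, C1), then Lindlar reduction; C6–C7 by the Baylis–Hillman reaction with methyl acrylate; the sulfone from the allylic acetate.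
5. C4 is set by NHC–copper-catalysed SN2' alkynylation of geranyl phosphate; the vinyl group becomes C5–C6 and the homoprenyl group becomes the side chain by an epoxide/selenoxide transposition.

Key step: step 14

Remark: the hand of the chiral ligands in steps 2 and 7 is chosen for the sense required; should the facial sense in practice be the opposite, the mirror-image ligand is used and nothing else changes.

**Route**

Step 1
Reactants: 1 geraniol
Product: 2 geranyl diethyl phosphate
Conditions: ClP(O)(OEt)2, pyridine, DMAP (cat.), CH2Cl2, 0 °C to rt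
Reagents that add atoms: diethyl chlorophosphate, CCOP(=O)(Cl)OCC
Why: O-phosphorylation of the primary allylic alcohol gives the leaving group needed for copper-catalysed allylic substitution; no stereocentre is formed and the E olefin is retained.

Step 2
Reactants: 2 geranyl diethyl phosphate; 3 ethynyltrimethylsilane
Product: 5 (S)-(3-ethenyl-3,7-dimethyloct-6-en-1-yn-1-yl)trimethylsilane, via diisobutyl[(trimethylsilyl)ethynyl]aluminium 4 (not isolated)
Conditions: 3, i-Bu2AlH, Et3N (5 mol%), hexanes, 50 °C; then 2, CuCl2·2H2O (5 mol%), chiral sulfonate-bridged NHC–silver complex [Ag(NHC)]2 (2.5 mol%), THF, −30 °C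
Reagents that add atoms: none
Why: NHC–copper-catalysed enantioselective allylic substitution (SN2') of the trisubstituted allylic phosphate by the alkynylalane creates the all-carbon quaternary centre C4 (methyl, alkynyl, vinyl, homoprenyl); the chiral sulfonate-NHC–copper complex selects the olefin face (catalyst control) and should give the S configuration that maps onto C4 of the target.

Step 3
Reactants: 5 (S)-(3-ethenyl-3,7-dimethyloct-6-en-1-yn-1-yl)trimethylsilane
Product: 8 (S)-3-ethynyl-3,7-dimethyloct-6-en-1-ol, via B-alkyl-9-BBN adduct 6 (not isolated), via silylated alkynol 7 (not isolated)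
Conditions: 9-BBN, THF, 0 °C to rt; then NaOH, H2O2, 0 °C to rt; then K2CO3, MeOH, rt (one pot)
Reagents that add atoms: hydrogen peroxide, OO
Why: anti-Markovnikov hydroboration of the monosubstituted vinyl group by 9-BBN (the trisubstituted olefin and the silylalkyne are much slower), oxidation of the C–B bond and base-mediated protodesilylation of the alkyne should give the C5–C6 hydroxyethyl arm and the free alkyne; C4 is not touched.

Step 4
Reactants: 8 (S)-3-ethynyl-3,7-dimethyloct-6-en-1-ol
Product: 9 (3S)-5-(3,3-dimethyloxiran-2-yl)-3-ethynyl-3-methylpentan-1-ol (both epimers at the oxirane CH)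
Conditions: mCPBA, NaHCO3, CH2Cl2, 0 °C
Reagents that add atoms: 3-chloroperoxybenzoic acid, OOC(=O)c1cccc(Cl)c1
Why: Prilezhaev epoxidation is selective for the electron-rich trisubstituted olefin (the terminal alkyne is inert); the new oxirane CH centre forms as both epimers, which does not matter because it is destroyed in step 5.

Step 5
Reactants: 9 (3S)-5-(3,3-dimethyloxiran-2-yl)-3-ethynyl-3-methylpentan-1-ol
Product: 11 (S,E)-3-ethynyl-3,7-dimethyloct-5-ene-1,7-diol, via hydroxy selenide 10 (not isolated)
Conditions: PhSeSePh, NaBH4, EtOH, rt; then 9, 60 °C; then THF, 30% H2O2, 0 °C to rt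
Reagents that add atoms: none
Why: epoxide-to-allylic-alcohol transposition: benzeneselenolate opens the oxirane at the less hindered secondary carbon and the selenoxide formed with H2O2 undergoes syn elimination away from the carbinol carbon, giving the (E)-allylic tertiary alcohol of the side chain; no stereocentre remains in the side chain.

Step 6
Reactants: 11 (S,E)-3-ethynyl-3,7-dimethyloct-5-ene-1,7-diol
Product: 12 (S,E)-3-ethynyl-3,7-dimethyl-1,7-bis[(triethylsilyl)oxy]oct-5-ene
Conditions: Et3SiOTf (2.5 equiv), 2,6-lutidine, CH2Cl2, −78 to 0 °C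
Reagents that add atoms: triethylsilyl trifluoromethanesulfonate, CC[Si](CC)(CC)OS(=O)(=O)C(F)(F)F
Why: silylation with the reactive triflate protects the primary (C6) and the hindered tertiary hydroxyl as triethylsilyl ethers in one operation; no stereocentre is affected.

Step 7
Reactants: 12 (S,E)-3-ethynyl-3,7-dimethyl-1,7-bis[(triethylsilyl)oxy]oct-5-ene; 13 (E)-4-acetoxy-2-methylbut-2-enal
Product: 14 (2E,4R,7S,9E)-4-hydroxy-3,7,11-trimethyl-11-[(triethylsilyl)oxy]-7-{2-[(triethylsilyl)oxy]ethyl}dodeca-2,9-dien-5-yn-1-yl acetate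
Conditions: 12 (2 equiv, excess recovered), Me2Zn, (S,S)-ProPhenol (20 mol%), Ph3PO (40 mol%), toluene, 0 °C; then 13
Reagents that add atoms: none
Why: zinc–ProPhenol-catalysed asymmetric alkynylation of the α,β-unsaturated aldehyde forms the C1–C2 bond; the dinuclear zinc catalyst controls the aldehyde face and should set C1 (R at this stage, the epimer of the target that steps 19 and 20 require), the remote C4 centre having no influence.

Step 8
Reactants: 14 the propargylic alcohol of step 7
Product: 15 (2E,4R,7S,9E)-4-[(tert-butyldimethylsilyl)oxy]-3,7,11-trimethyl-11-[(triethylsilyl)oxy]-7-{2-[(triethylsilyl)oxy]ethyl}dodeca-2,9-dien-5-yn-1-yl acetate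
Conditions: t-BuMe2SiOTf, 2,6-lutidine, CH2Cl2, −78 °C
Reagents that add atoms: tert-butyldimethylsilyl trifluoromethanesulfonate, CC(C)(C)[Si](C)(C)OS(=O)(=O)C(F)(F)F
Why: silyl triflate/lutidine silylation protects the hindered propargylic alcohol as its TBS ether without acyl migration; the configuration at C1 is retained.

Step 9
Reactants: 15 the silylated enynyl acetate of step 8
Product: 16 (2E,4S,5Z,7S,9E)-4-[(tert-butyldimethylsilyl)oxy]-3,7,11-trimethyl-11-[(triethylsilyl)oxy]-7-{2-[(triethylsilyl)oxy]ethyl}dodeca-2,5,9-trien-1-yl acetate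
Conditions: H2 (1 atm), Pd/CaCO3 poisoned with Pb(OAc)2 (Lindlar catalyst), quinoline, EtOAc, rt
Reagents that add atoms: none
Why: Lindlar semi-hydrogenation adds H2 syn to the alkyne and should stop at the cis C2=C3 olefin (the tri- and disubstituted olefins are not reduced under quinoline poisoning); the C1 descriptor changes from R to S only because the substituent priorities change.

Step 10
Reactants: 16 the (E)-allylic acetate of step 9
Product: 17 {[(2E,4S,5Z,7S,9E)-4-[(tert-butyldimethylsilyl)oxy]-3,7,11-trimethyl-11-[(triethylsilyl)oxy]-7-{2-[(triethylsilyl)oxy]ethyl}dodeca-2,5,9-trien-1-yl]sulfonyl}benzene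
Conditions: PhSO2Na, Pd(PPh3)4 (5 mol%), THF/DMF, rt
Reagents that add atoms: sodium benzenesulfinate, [Na+].[O-]S(=O)c1ccccc1
Why: Tsuji–Trost allylic substitution: zerovalent palladium ionises the primary allylic acetate and the sulfinate attacks the unhindered terminus C9 of the π-allyl complex, giving the linear (E)-allylic sulfone; C1 and C4 are untouched.

Step 11
Reactants: 17 the allylic sulfone of step 10
Product: 18 (3S,4Z,6S,7E)-6-[(tert-butyldimethylsilyl)oxy]-3,7-dimethyl-3-{(E)-4-methyl-4-[(triethylsilyl)oxy]pent-2-en-1-yl}-9-(phenylsulfonyl)nona-4,7-dienal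
Conditions: (COCl)2, DMSO, CH2Cl2, −78 °C; 17, −78 to −40 °C; Et3N, to 0 °C
Reagents that add atoms: none
Why: under Swern conditions a primary triethylsilyl ether is cleaved and oxidised directly to the aldehyde while the secondary TBS and tertiary triethylsilyl ethers survive, so C6 is unveiled as the aldehyde in one step.

Step 12
Reactants: 18 the aldehyde of step 11; 19 methyl acrylate
Product: 20 methyl (5S,6Z,8S,9E)-8-[(tert-butyldimethylsilyl)oxy]-3-hydroxy-5,9-dimethyl-2-methylidene-5-{(E)-4-methyl-4-[(triethylsilyl)oxy]pent-2-en-1-yl}-11-(phenylsulfonyl)undeca-6,9-dienoate (both C3 epimers)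
Conditions: 19 (excess), DABCO (1 equiv), MeOH (additive), rt
Reagents that add atoms: none
Why: Morita–Baylis–Hillman reaction: the DABCO–acrylate zwitterion adds to the aldehyde and forms the C6–C7 bond; the C6 carbinol forms as both epimers, which does not matter because C6 becomes sp2 in step 14.

Step 13
Reactants: 20 the Baylis–Hillman adduct of step 12
Product: 21 methyl (5S,6Z,8S,9E)-3-acetoxy-8-[(tert-butyldimethylsilyl)oxy]-5,9-dimethyl-2-methylidene-5-{(E)-4-methyl-4-[(triethylsilyl)oxy]pent-2-en-1-yl}-11-(phenylsulfonyl)undeca-6,9-dienoate (both C3 epimers)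
Conditions: Ac2O, pyridine, DMAP (cat.), CH2Cl2, 0 °C
Reagents that add atoms: acetic anhydride, CC(=O)OC(C)=O
Why: DMAP-catalysed acetylation of the secondary allylic alcohol turns C6–O into the leaving group of the SN2' electrophile; C1 and C4 are unchanged.

Step 14
Reactants: 21 the Baylis–Hillman acetate of step 13
Product: 22 macrocyclic sulfone ester: 11-membered carbocycle with (1S)-OTBS, (4S) quaternary carbon bearing the silylated side chain, CO2Me on C7, SO2Ph on C9 (both C9 epimers); olefins 2Z, 6E (C5 cis to C8 in the ring), 10E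
Conditions: KN(SiMe3)2 (1.3 equiv), THF (final 0.002 M), −78 °C; syringe-pump addition of 21, then −78 to −20 °C
Reagents that add atoms: none
Why: KN(SiMe3)2 removes the most acidic proton, that of the allylic sulfone at C9, and the α-sulfonyl allyl anion adds through C9 to the unsubstituted acrylate terminus C8; the ester enolate then expels the C6 acetate (E1cB), so the sequence is an intramolecular SN2' substitution of a Morita–Baylis–Hillman acetate. The closest known reaction types are the SN2' alkylation of Baylis–Hillman acetates by stabilised carbanions and the sulfone-anion allylation used to close humulene- and germacrene-type carbocycles. The 11-membered ring closes in an 11-endo-trig conjugate addition (C8 and C7 both end up in the ring). The only stereocentre formed, C9, arises as a mixture and is erased in step 16; the geometry of the new C6=C7 olefin (C5 trans to the ester, cis to C8 inside the ring) follows from the E1cB transition state that keeps the C5 chain away from the ester (allylic 1,3-strain) and is also the less strained ring olefin. The step needs attack through C9 (α) and not C11 (γ), and ring closure and not oligomerisation: the γ terminus is fully substituted and would give a 9-membered ring, the substrate is added slowly at high dilution, and the cis C2=C3 olefin together with the quaternary C4 folds the chain so that C9 and C8 meet.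

Step 15
Reactants: 22 the macrocyclic sulfone ester of step 14
Product: 23 macrocyclic sulfone alcohol: as 22 but with CH2OH on C7 (both C9 epimers)
Conditions: i-Bu2AlH (2.5 equiv), CH2Cl2, −78 °C; Rochelle salt work-up
Reagents that add atoms: none
Why: i-Bu2AlH reduces the conjugated methyl ester by 1,2-addition to the primary allylic alcohol C12 (sulfone and silyl ethers are inert at −78 °C), which removes the ester before the hydride-based desulfonylation.

Step 16
Reactants: 23 the macrocyclic sulfone alcohol of step 15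
Product: 24 macrocyclic triene alcohol: 11-membered carbocycle, (1S)-OTBS, (4S), CH2OH on C7, C9 now CH2; olefins 2Z, 6E, 10E
Conditions: PdCl2(dppp) (5 mol%), LiBHEt3 (3 equiv), THF, 0 °C
Reagents that add atoms: none
Why: palladium-catalysed reductive desulfonylation of the allylic sulfone (ionisation to the π-allyl complex, hydride delivery to C9, the less substituted terminus) removes the activating group without shifting or isomerising the (E)-C10=C11 olefin; the C9 stereocentre disappears.

Step 17
Reactants: 24 the macrocyclic triene alcohol of step 16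
Product: 25 macrocyclic enal: as 24 but with CHO on C7
Conditions: MnO2 (activated, excess), CH2Cl2, rt
Reagents that add atoms: none
Why: MnO2 oxidises only the primary allylic alcohol to the (E)-enal (C1 is silylated) without olefin isomerisation.

Step 18
Reactants: 25 the macrocyclic enal of step 17
Product: 26 macrocyclic diol enal: (1S)-OH, (4S), free tertiary alcohol in the side chain, CHO on C7; olefins 2Z, 6E, 10E
Conditions: HF·pyridine, pyridine, THF, 0 °C to rt
Reagents that add atoms: none
Why: buffered HF·pyridine cleaves the secondary TBS and tertiary triethylsilyl ethers in one operation under conditions mild enough for the enal and the doubly allylic C1 carbinol; no stereocentre is affected.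

Step 19
Reactants: 26 the macrocyclic diol enal of step 18
Product: 27 (1S,2Z,4S,6E,10S,11S)-10,11-epoxy alcohol: 7-formyl-4-[(E)-4-hydroxy-4-methylpent-2-en-1-yl]-4,11-dimethyl-10,11-epoxycycloundeca-2,6-dien-1-ol
Conditions: Ti(OiPr)4 (1.1 equiv), L-(+)-diisopropyl tartrate (1.3 equiv), t-BuOOH (2 equiv), 4 Å molecular sieves, CH2Cl2, −20 °C
Reagents that add atoms: tert-butyl hydroperoxide, CC(C)(C)OO
Why: matched Sharpless asymmetric epoxidation of the secondary allylic alcohol: the titanium tartrate delivers oxygen to the C10=C11 face on the side of its bound C1–O with the ring bond C1–C2 on the opposite face (erythro product, also the sense favoured by allylic 1,2-strain), setting C10 (S) and C11 (S) by combined substrate and reagent control; the hindered cis C2=C3 olefin, the tertiary allylic alcohol and the enal should not react.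

Step 20
Reactants: 27 the (1S)-epoxy alcohol of step 19; 28 3-methylbut-2-enoic acid
Product: 29 (1R,2Z,4S,6E,10S,11R)-7-formyl-4-[(E)-4-hydroxy-4-methylpent-2-en-1-yl]-4,11-dimethyl-10,11-epoxycycloundeca-2,6-dien-1-yl 3-methylbut-2-enoate (the target)
Conditions: 28, PPh3, diisopropyl azodicarboxylate, toluene, 0 °C to rt
Reagents that add atoms: none
Why: Mitsunobu esterification: the C1 alkoxyphosphonium ion is displaced by 3-methylbut-2-enoate in an SN2 reaction with inversion, which converts the (1S)-erythro epoxy alcohol into the (1R)-threo ester of the target in the same step that introduces the acyl group; the tertiary alcohol does not react.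

**Compound list**

1 | geraniol | CC(C)=CCC/C(C)=C/CO | starting material
2 | geranyl diethyl phosphate | CC(C)=CCC/C(C)=C/COP(=O)(OCC)OCC | intermediate
3 | ethynyltrimethylsilane | C#C[Si](C)(C)C | starting material
4 | diisobutyl[(trimethylsilyl)ethynyl]aluminium | CC(C)C[Al](CC(C)C)C#C[Si](C)(C)C | intermediate (not isolated)
5 | (S)-(3-ethenyl-3,7-dimethyloct-6-en-1-yn-1-yl)trimethylsilane | C[Si](C)(C)C#C[C@@](C)(CCC=C(C)C)C=C | intermediate
6 | 9-{(R)-3,7-dimethyl-3-[(trimethylsilyl)ethynyl]oct-6-en-1-yl}-9-borabicyclo[3.3.1]nonane | C[Si](C)(C)C#C[C@@](C)(CCC=C(C)C)CCB1C2CCCC1CCC2 | intermediate (not isolated)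
7 | (S)-3,7-dimethyl-3-[(trimethylsilyl)ethynyl]oct-6-en-1-ol | C[Si](C)(C)C#C[C@@](C)(CCC=C(C)C)CCO | intermediate (not isolated)
8 | (S)-3-ethynyl-3,7-dimethyloct-6-en-1-ol | C#C[C@@](C)(CCC=C(C)C)CCO | intermediate
9 | (3S)-5-(3,3-dimethyloxiran-2-yl)-3-ethynyl-3-methylpentan-1-ol (both oxirane epimers) | C#C[C@@](C)(CCC1OC1(C)C)CCO | intermediate
10 | (3S)-3-ethynyl-3,7-dimethyl-6-(phenylselanyl)octane-1,7-diol (both C6 epimers) | C#C[C@@](C)(CCC([Se]c1ccccc1)C(C)(C)O)CCO | intermediate (not isolated)
11 | (S,E)-3-ethynyl-3,7-dimethyloct-5-ene-1,7-diol | C#C[C@@](C)(C/C=C/C(C)(C)O)CCO | intermediate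
12 | (S,E)-3-ethynyl-3,7-dimethyl-1,7-bis[(triethylsilyl)oxy]oct-5-ene | C#C[C@@](C)(C/C=C/C(C)(C)O[Si](CC)(CC)CC)CCO[Si](CC)(CC)CC | intermediate
13 | (E)-4-acetoxy-2-methylbut-2-enal | CC(=O)OC/C=C(\C)C=O | starting material
14 | (2E,4R,7S,9E)-4-hydroxy-3,7,11-trimethyl-11-[(triethylsilyl)oxy]-7-{2-[(triethylsilyl)oxy]ethyl}dodeca-2,9-dien-5-yn-1-yl acetate | CC(=O)OC/C=C(\C)[C@@H](O)C#C[C@@](C)(C/C=C/C(C)(C)O[Si](CC)(CC)CC)CCO[Si](CC)(CC)CC | intermediate
15 | 4-O-TBS ether of 14 (2E,4R,7S,9E) | CC(=O)OC/C=C(\C)[C@@H](O[Si](C)(C)C(C)(C)C)C#C[C@@](C)(C/C=C/C(C)(C)O[Si](CC)(CC)CC)CCO[Si](CC)(CC)CC | intermediate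
16 | (2E,4S,5Z,7S,9E)-4-[(tert-butyldimethylsilyl)oxy]-3,7,11-trimethyl-11-[(triethylsilyl)oxy]-7-{2-[(triethylsilyl)oxy]ethyl}dodeca-2,5,9-trien-1-yl acetate | CC(=O)OC/C=C(\C)[C@@H](O[Si](C)(C)C(C)(C)C)/C=C\[C@@](C)(C/C=C/C(C)(C)O[Si](CC)(CC)CC)CCO[Si](CC)(CC)CC | intermediate
17 | allylic phenyl sulfone corresponding to 16 (SO2Ph in place of OAc on C9) | O=S(=O)(c1ccccc1)C/C=C(\C)[C@@H](O[Si](C)(C)C(C)(C)C)/C=C\[C@@](C)(C/C=C/C(C)(C)O[Si](CC)(CC)CC)CCO[Si](CC)(CC)CC | intermediate
18 | (3S,4Z,6S,7E)-6-[(tert-butyldimethylsilyl)oxy]-3,7-dimethyl-3-{(E)-4-methyl-4-[(triethylsilyl)oxy]pent-2-en-1-yl}-9-(phenylsulfonyl)nona-4,7-dienal | O=S(=O)(c1ccccc1)C/C=C(\C)[C@@H](O[Si](C)(C)C(C)(C)C)/C=C\[C@@](C)(C/C=C/C(C)(C)O[Si](CC)(CC)CC)CC=O | intermediate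
19 | methyl acrylate | C=CC(=O)OC | starting material
20 | Baylis–Hillman adduct, methyl (5S,6Z,8S,9E)-3-hydroxy-2-methylidene undeca-6,9-dienoate as named in step 12 (both C3 epimers) | O=S(=O)(c1ccccc1)C/C=C(\C)[C@@H](O[Si](C)(C)C(C)(C)C)/C=C\[C@@](C)(C/C=C/C(C)(C)O[Si](CC)(CC)CC)CC(O)C(=C)C(=O)OC | intermediate
21 | Baylis–Hillman acetate, the 3-acetate of 20 (both C3 epimers) | O=S(=O)(c1ccccc1)C/C=C(\C)[C@@H](O[Si](C)(C)C(C)(C)C)/C=C\[C@@](C)(C/C=C/C(C)(C)O[Si](CC)(CC)CC)CC(OC(C)=O)C(=C)C(=O)OC | intermediate
22 | macrocyclic sulfone ester (1S,2Z,4S,6E,10E; CO2Me on C7; SO2Ph on C9, both epimers) | C1(S(=O)(=O)c2ccccc2)/C=C(\C)[C@@H](O[Si](C)(C)C(C)(C)C)/C=C\[C@@](C)(C/C=C/C(C)(C)O[Si](CC)(CC)CC)C/C=C(/C(=O)OC)C1 | intermediate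
23 | macrocyclic sulfone alcohol (as 22, CH2OH on C7) | C1(S(=O)(=O)c2ccccc2)/C=C(\C)[C@@H](O[Si](C)(C)C(C)(C)C)/C=C\[C@@](C)(C/C=C/C(C)(C)O[Si](CC)(CC)CC)C/C=C(/CO)C1 | intermediate
24 | macrocyclic triene alcohol (1S,2Z,4S,6E,10E; CH2OH on C7; OTBS on C1; side-chain OSiEt3) | C1/C=C(\C)[C@@H](O[Si](C)(C)C(C)(C)C)/C=C\[C@@](C)(C/C=C/C(C)(C)O[Si](CC)(CC)CC)C/C=C(/CO)C1 | intermediate
25 | macrocyclic enal (as 24, CHO on C7) | C1/C=C(\C)[C@@H](O[Si](C)(C)C(C)(C)C)/C=C\[C@@](C)(C/C=C/C(C)(C)O[Si](CC)(CC)CC)C/C=C(/C=O)C1 | intermediate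
26 | macrocyclic diol enal (1S,2Z,4S,6E,10E; free C1–OH and side-chain tertiary OH) | C1/C=C(\C)[C@@H](O)/C=C\[C@@](C)(C/C=C/C(C)(C)O)C/C=C(/C=O)C1 | intermediate
27 | (1S,2Z,4S,6E,10S,11S)-epoxy alcohol (C1 epimer of the target alcohol) | O[C@H]1/C=C\[C@@](C)(C/C=C/C(C)(C)O)C/C=C(/C=O)CC[C@@H]2O[C@]21C | intermediate
28 | 3-methylbut-2-enoic acid | CC(C)=CC(=O)O | starting material
29 | (1R,2Z,4S,6E,10S,11R)-7-formyl-4-[(E)-4-hydroxy-4-methylpent-2-en-1-yl]-4,11-dimethyl-10,11-epoxycycloundeca-2,6-dien-1-yl 3-methylbut-2-enoate | CC(C)=CC(=O)O[C@@H]1/C=C\[C@@](C)(C/C=C/C(C)(C)O)C/C=C(/C=O)CC[C@@H]2O[C@]21C | target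

**Step count and risks**

Total step count: 20. Longest linear sequence: 20 steps (1 to 29).

The three steps most likely to fail:

Step 14 (macrocyclisation). Intermolecular conjugate addition (oligomerisation) or deprotonation next to the acetate may outrun closure of the strained 11-membered ring. Fallback, a classical sulfone-anion alkylation of an allylic halide: setting out from 20, N-bromosuccinimide/Me2S in CH2Cl2 at 0 °C should convert the Baylis–Hillman alcohol with allylic transposition into the (Z)-2-(bromomethyl)enoate F1. Slow addition of F1 to LiN(SiMe3)2 in THF at high dilution (−78 to 0 °C) should close the ring by direct SN2 displacement of bromide at C8 by the C9 sulfonyl carbanion, and the route is rejoined at 22.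

Step 20 (Mitsunobu inversion). Activation of the hindered carbinol flanked by the oxirane and the cis olefin may be slow, and elimination, SN2' attack or ionisation with loss of stereochemical integrity may compete. Fallback, sulfonate displacement by a carboxylate salt: setting out from 27, MsCl/Et3N in CH2Cl2 at −20 °C should give the C1 methanesulfonate F2 (the tertiary alcohol does not react). F2 is then displaced with inversion by caesium 3-methylbut-2-enoate (from 28 and Cs2CO3; 18-crown-6, toluene, 50 °C), which returns to the route at 29.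

Step 7 (asymmetric alkynylation). Facial selectivity or conversion may be poor with the bulky tertiary-alkyl acetylene and the α-branched enal. Fallback, addition followed by oxidation and reagent-controlled reduction: setting out from 12 and 13, deprotonation of 12 with n-BuLi (THF, −78 °C) and addition to 13 should give the propargylic alcohol as a mixture of C1 epimers F3. Dess–Martin oxidation then gives the ynone F4, and reduction with (R)-2-methyl-CBS-oxazaborolidine and catecholborane (toluene, −78 °C; the alkynyl group acts as the small substituent) returns to the route at 14.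

**Further compounds**

F1 | step 14 | methyl (2Z,5S,6Z,8S,9E)-2-(bromomethyl)-8-[(tert-butyldimethylsilyl)oxy]-5,9-dimethyl-5-{(E)-4-methyl-4-[(triethylsilyl)oxy]pent-2-en-1-yl}-11-(phenylsulfonyl)undeca-2,6,9-trienoate | O=S(=O)(c1ccccc1)C/C=C(\C)[C@@H](O[Si](C)(C)C(C)(C)C)/C=C\[C@@](C)(C/C=C/C(C)(C)O[Si](CC)(CC)CC)C/C=C(/C(=O)OC)CBr
F2 | step 20 | C1 methanesulfonate of the (1S,2Z,4S,6E,10S,11S)-epoxy alcohol 27 | CS(=O)(=O)O[C@H]1/C=C\[C@@](C)(C/C=C/C(C)(C)O)C/C=C(/C=O)CC[C@@H]2O[C@]21C
F3 | step 7 | (2E,7S,9E)-4-hydroxy-3,7,11-trimethyl-11-[(triethylsilyl)oxy]-7-{2-[(triethylsilyl)oxy]ethyl}dodeca-2,9-dien-5-yn-1-yl acetate (both C4 epimers) | CC(=O)OC/C=C(\C)C(O)C#C[C@@](C)(C/C=C/C(C)(C)O[Si](CC)(CC)CC)CCO[Si](CC)(CC)CC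
F4 | step 7 | (2E,7S,9E)-3,7,11-trimethyl-4-oxo-11-[(triethylsilyl)oxy]-7-{2-[(triethylsilyl)oxy]ethyl}dodeca-2,9-dien-5-yn-1-yl acetate | CC(=O)OC/C=C(\C)C(=O)C#C[C@@](C)(C/C=C/C(C)(C)O[Si](CC)(CC)CC)CCO[Si](CC)(CC)CC
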